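Ring D is cut at the O1'–C2' bond. In the target, O1' links C8a' of ring B to the quaternary C2', which carries two methyl groups and sits next to the hydroxylated C3'; such an arrangement arises when a phenol oxygen adds to the gem-dimethyl carbon of an adjacent 2,3-epoxy-3-methylbutyl chain. The key step does this under acid: the free phenol attacks the (2R)-oxirane in a 6-endo sense, closes ring D and passes the single catalyst-made stereocentre on to C3' untouched. The precursor is 2-benzyloxy-4-bromo-6-(epoxyprenyl)phenol, freed from its silyl ether without base. C3' then directs oxygenation at C4', and the bromide serves an enantioselective flavanone-forming conjugate addition.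

Key step: step 8

Remark on locants: primed numbers refer to the dimethylchroman unit (ring D fused to ring B), unprimed numbers to the flavanone; the target is (2S)-7-hydroxy-2-[(3R,4S)-3,4,8-trihydroxy-2,2-dimethylchroman-6-yl]chroman-4-one, with the C3' and C4' hydroxyls trans.

Design remark: the phenol passes through the epoxidation as a silyl ether and is unmasked by acetic-acid-buffered fluoride, because a phenoxide next to the epoxide (as basic ester cleavage would give) closes the five-membered ring at C3' before any acid is added.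

Assumption: the palladium/pyridine-oxazoline catalyst is taken to add the aryl group to chromone with the same facial sense as to 3-substituted cyclohexenones, which makes the (R)-ligand the one leading to the (2S)-flavanone; a model addition would confirm this before material is committed.

Assumption: compounds 1, 3 and 19 are taken to be commercially available.

Step 1
Reactants: 1 2-(benzyloxy)phenol
Product: 2 2-(benzyloxy)-4-bromophenol
Conditions: NBS (1.0 equiv), MeCN, 0 °C
Reagents that add atoms: N-bromosuccinimide, O=C1CCC(=O)N1Br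
Why: Electrophilic aromatic bromination is steered by the free hydroxyl, the stronger of the two donors, to its para position, which is the carbon that becomes C6' and later carries the flavanone.

Step 2
Reactants: 2 2-(benzyloxy)-4-bromophenol; 3 3-chloro-3-methylbut-1-yne
Product: 4 2-(benzyloxy)-4-bromo-1-[(2-methylbut-3-yn-2-yl)oxy]benzene
Conditions: CuCl2·2H2O (0.5 mol%), DBU, MeCN, 0 °C
Reagents that add atoms: none
Why: Copper-catalysed O-alkylation of a phenol by a tertiary propargylic chloride is the standard entry to aryl 1,1-dimethylpropargyl ethers, which plain Williamson conditions do not reach at a tertiary carbon.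

Step 3
Reactants: 4 2-(benzyloxy)-4-bromo-1-[(2-methylbut-3-yn-2-yl)oxy]benzene
Product: 5 2-(benzyloxy)-4-bromo-1-[(2-methylbut-3-en-2-yl)oxy]benzene
Conditions: H2 (1 atm), Pd/CaCO3 poisoned with Pb(OAc)2, quinoline, EtOAc, rt
Reagents that add atoms: none
Why: Lindlar semihydrogenation should stop at the terminal alkene and leave the aryl bromide and the benzyl ether untouched.

Step 4
Reactants: 5 2-(benzyloxy)-4-bromo-1-[(2-methylbut-3-en-2-yl)oxy]benzene
Product: 7 2-(benzyloxy)-4-bromo-6-(3-methylbut-2-en-1-yl)phenol, via ortho-dienone 6 (not isolated)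
Conditions: PhNEt2, 130 °C
Reagents that add atoms: none
Why: Aromatic Claisen rearrangement, in which the [3,3] shift of the 1,1-dimethylallyl ether can end productively only at the one unsubstituted ortho carbon (the other ortho and the para position are blocked) and tautomerisation of dienone 6 gives the ortho-prenylphenol with the allyl unit turned into the linear prenyl group.

Step 5
Reactants: 7 2-(benzyloxy)-4-bromo-6-(3-methylbut-2-en-1-yl)phenol
Product: 8 [2-(benzyloxy)-4-bromo-6-(3-methylbut-2-en-1-yl)phenoxy](tert-butyl)dimethylsilane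
Conditions: TBSCl, imidazole, DMF, rt
Reagents that add atoms: tert-butyldimethylsilyl chloride, CC(C)(C)[Si](C)(C)Cl
Why: Phenol silylation masks the nucleophilic and oxidisable hydroxyl for the basic epoxidation medium, and the silyl ether, shielded by two ortho substituents, can later be removed by fluoride without forming a phenoxide.

Step 6
Reactants: 8 [2-(benzyloxy)-4-bromo-6-(3-methylbut-2-en-1-yl)phenoxy](tert-butyl)dimethylsilane
Product: 9 [2-(benzyloxy)-4-bromo-6-{[(2R)-3,3-dimethyloxiran-2-yl]methyl}phenoxy](tert-butyl)dimethylsilane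
Conditions: D-fructose-derived Shi ketone (1,2:4,5-di-O-isopropylidene-β-D-erythro-2,3-hexodiulo-2,6-pyranose, 30 mol%), Oxone (2KHSO5·KHSO4·K2SO4), K2CO3, Bu4NHSO4, MeCN/CH2(OMe)2/aq. Na2B4O7 buffer (pH 10.5), 0 °C
Reagents that add atoms: potassium peroxymonosulfate (active salt of Oxone), [K+].[O-]S(=O)(=O)OO
Why: Shi asymmetric epoxidation, in which the chiral dioxirane formed from the D-fructose-derived ketone transfers oxygen to the trisubstituted prenyl alkene through the spiro transition state and should give the (R)-epoxide, the only catalyst-set stereocentre of ring D.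

Step 7
Reactants: 9 [2-(benzyloxy)-4-bromo-6-{[(2R)-3,3-dimethyloxiran-2-yl]methyl}phenoxy](tert-butyl)dimethylsilane
Product: 10 2-(benzyloxy)-4-bromo-6-{[(2R)-3,3-dimethyloxiran-2-yl]methyl}phenol
Conditions: Bu4NF, AcOH (1:1.5), THF, 0 °C; pH 7 work-up, crude product used at once
Reagents that add atoms: none
Why: Fluoride-mediated cleavage of the aryl silyl ether, buffered by acetic acid, should release the phenol in its protonated form so that no phenoxide is present to attack C3' in a five-membered ring closure.

Step 8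
Reactants: 10 2-(benzyloxy)-4-bromo-6-{[(2R)-3,3-dimethyloxiran-2-yl]methyl}phenol
Product: 11 (3R)-8-(benzyloxy)-6-bromo-2,2-dimethylchroman-3-ol
Conditions: CSA (10 mol%), CH2Cl2, −20 → 0 °C
Reagents that add atoms: none
Why: The sulfonic acid protonates (or strongly hydrogen-bonds) the oxirane oxygen, the bond from that oxygen to the dimethyl-substituted carbon lengthens as positive charge builds at this tertiary centre, and the C8a' phenol oxygen attacks it to form O1'–C2', after which proton loss returns the acid. The closest known reaction type is the acid-promoted cyclisation of ortho-(2,3-epoxy-3-methylbutyl)phenols to 3-hydroxy-2,2-dimethylchromans. Ring D closes in the 6-endo-tet mode. No stereocentre is created, since C2' carries two methyl groups and the C3'–O bond is never broken, so C3' keeps the R configuration written in by the epoxidation and the former oxirane oxygen simply becomes the C3' hydroxyl. The step needs 6-endo over 5-exo regioselectivity (attack at C3' would give a 2-(2-hydroxypropan-2-yl)dihydrobenzofuran), and this is secured by the absence of phenoxide, by the cation-stabilising gem-dimethyl terminus and by a non-nucleophilic solvent. Low temperature and a catalytic amount of acid should also hold back the competing hydride shift of the opened epoxide to a ketone (Meinwald rearrangement).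

Step 9
Reactants: 11 (3R)-8-(benzyloxy)-6-bromo-2,2-dimethylchroman-3-ol
Product: 12 {[(3R)-8-(benzyloxy)-6-bromo-2,2-dimethylchroman-3-yl]oxy}(tert-butyl)dimethylsilane
Conditions: TBSOTf, 2,6-lutidine, CH2Cl2, 0 °C
Reagents that add atoms: tert-butyldimethylsilyl trifluoromethanesulfonate, CC(C)(C)[Si](C)(C)OS(=O)(=O)C(F)(F)F
Why: Silylation of the hindered secondary C3' alcohol by the silyl triflate protects the carbinol from oxidation and installs the bulky group that is to screen one face of C4'.

Step 10
Reactants: 12 {[(3R)-8-(benzyloxy)-6-bromo-2,2-dimethylchroman-3-yl]oxy}(tert-butyl)dimethylsilane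
Product: 14 (3R,4S)-8-(benzyloxy)-6-bromo-3-[(tert-butyldimethylsilyl)oxy]-2,2-dimethylchroman-4-ol, via C4' benzylic cation 13 (not isolated)
Conditions: DDQ (1.3 equiv), ClCH2CH2Cl/aq. pH 7 phosphate buffer (10:1), 40 °C
Reagents that add atoms: water, O
Why: DDQ benzylic C–H oxidation as practised on 3-oxygenated chromans (flavan-3-ols), in which hydride abstraction from C4' of the electron-rich catechol-diether ring B gives cation 13 stabilised by O1', and water should add to the face opposite the neighbouring C3' silyloxy group to set C4' as S (3',4'-trans).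

Step 11
Reactants: 14 (3R,4S)-8-(benzyloxy)-6-bromo-3-[(tert-butyldimethylsilyl)oxy]-2,2-dimethylchroman-4-ol
Product: 15 (3R,4S)-8-(benzyloxy)-6-bromo-3,4-bis[(tert-butyldimethylsilyl)oxy]-2,2-dimethylchromane
Conditions: TBSOTf, 2,6-lutidine, CH2Cl2, 0 °C → rt
Reagents that add atoms: tert-butyldimethylsilyl trifluoromethanesulfonate, CC(C)(C)[Si](C)(C)OS(=O)(=O)C(F)(F)F
Why: Silyl protection of the benzylic C4' alcohol removes the last acidic proton before the organolithium step and leaves two hydroxyl protecting groups that can be removed together at the end.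

Step 12
Reactants: 15 (3R,4S)-8-(benzyloxy)-6-bromo-3,4-bis[(tert-butyldimethylsilyl)oxy]-2,2-dimethylchromane
Product: 18 {(3R,4S)-8-(benzyloxy)-3,4-bis[(tert-butyldimethylsilyl)oxy]-2,2-dimethylchroman-6-yl}boronic acid, via aryllithium 16 (not isolated), via lithium triisopropoxyborate 17 (not isolated)
Conditions: n-BuLi, THF, −78 °C; B(OiPr)3, −78 °C → rt; aq. NH4Cl
Reagents that add atoms: triisopropyl borate, CC(C)OB(OC(C)C)OC(C)C; water, O
Why: Bromine–lithium exchange followed by borate trapping and mild hydrolysis is the standard route from an aryl bromide to the free boronic acid, and at −78 °C the exchange should outrun deprotonation at the benzylic ether positions.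

Step 13
Reactants: 19 7-hydroxychromone (7-hydroxy-4H-chromen-4-one)
Product: 20 7-(benzyloxy)-4H-chromen-4-one
Conditions: BnBr, K2CO3, acetone, reflux
Reagents that add atoms: benzyl bromide, BrCc1ccccc1
Why: Williamson etherification of the acidic 7-hydroxyl under carbonate conditions, which are too mild to open the pyranone ring.

Step 14
Reactants: 18 {(3R,4S)-8-(benzyloxy)-3,4-bis[(tert-butyldimethylsilyl)oxy]-2,2-dimethylchroman-6-yl}boronic acid; 20 7-(benzyloxy)-4H-chromen-4-one
Product: 21 (2S)-7-(benzyloxy)-2-{(3R,4S)-8-(benzyloxy)-3,4-bis[(tert-butyldimethylsilyl)oxy]-2,2-dimethylchroman-6-yl}chroman-4-one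
Conditions: Pd(OCOCF3)2 (5 mol%), (R)-t-BuPyOx [(R)-4-tert-butyl-2-(pyridin-2-yl)-4,5-dihydrooxazole, 6 mol%], NH4PF6 (30 mol%), H2O (5 equiv), ClCH2CH2Cl, 60 °C
Reagents that add atoms: none
Why: Palladium-catalysed asymmetric conjugate addition of an arylboronic acid to a chromone, in which transmetalation to the cationic divalent palladium–pyridine-oxazoline complex, enantiodetermining carbopalladation of the C2–C3 double bond and protonolysis of the palladium enolate give the flavanone, with C2 set as S by the (R)-ligand under catalyst control (the chroman stereocentres are remote) and without any base that could racemise C2 through ring opening.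

Step 15
Reactants: 21 (2S)-7-(benzyloxy)-2-{(3R,4S)-8-(benzyloxy)-3,4-bis[(tert-butyldimethylsilyl)oxy]-2,2-dimethylchroman-6-yl}chroman-4-one
Product: 22 (2S)-2-{(3R,4S)-3,4-bis[(tert-butyldimethylsilyl)oxy]-8-hydroxy-2,2-dimethylchroman-6-yl}-7-hydroxychroman-4-one
Conditions: H2 (1 atm), Pd/C (10%), EtOAc, rt, stopped after uptake of 2 equiv
Reagents that add atoms: none
Why: Catalytic hydrogenolysis should cleave the two aryl benzyl ethers well before the flavanone C2–O1 bond or the aryl ketone under neutral conditions, while the benzylic C4' oxygen stays shielded as its silyl ether.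

Step 16
Reactants: 22 (2S)-2-{(3R,4S)-3,4-bis[(tert-butyldimethylsilyl)oxy]-8-hydroxy-2,2-dimethylchroman-6-yl}-7-hydroxychroman-4-one
Product: 23 (2S)-7-hydroxy-2-[(3R,4S)-3,4,8-trihydroxy-2,2-dimethylchroman-6-yl]chroman-4-one (CNP0281318.3)
Conditions: HF·pyridine, pyridine, THF, 0 °C → rt
Reagents that add atoms: none
Why: Fluoride-mediated desilylation under weakly acidic, non-basic conditions should free the C3' and C4' hydroxyls without enolising the flavanone (no epimerisation at C2) and without ionising the C4' carbinol.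

Compound list

1 | 2-(benzyloxy)phenol | Oc1ccccc1OCc1ccccc1 | starting material
2 | 2-(benzyloxy)-4-bromophenol | Oc1ccc(Br)cc1OCc1ccccc1 | intermediate
3 | 3-chloro-3-methylbut-1-yne | C#CC(C)(C)Cl | starting material
4 | 2-(benzyloxy)-4-bromo-1-[(2-methylbut-3-yn-2-yl)oxy]benzene | C#CC(C)(C)Oc1ccc(Br)cc1OCc1ccccc1 | intermediate
5 | 2-(benzyloxy)-4-bromo-1-[(2-methylbut-3-en-2-yl)oxy]benzene | C=CC(C)(C)Oc1ccc(Br)cc1OCc1ccccc1 | intermediate
6 | 2-(benzyloxy)-4-bromo-6-(3-methylbut-2-en-1-yl)cyclohexa-2,4-dien-1-one (racemic at C6, formed in situ) | CC(C)=CCC1C=C(Br)C=C(OCc2ccccc2)C1=O | intermediate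
7 | 2-(benzyloxy)-4-bromo-6-(3-methylbut-2-en-1-yl)phenol | CC(C)=CCc1cc(Br)cc(OCc2ccccc2)c1O | intermediate
8 | [2-(benzyloxy)-4-bromo-6-(3-methylbut-2-en-1-yl)phenoxy](tert-butyl)dimethylsilane | CC(C)=CCc1cc(Br)cc(OCc2ccccc2)c1O[Si](C)(C)C(C)(C)C | intermediate
9 | [2-(benzyloxy)-4-bromo-6-{[(2R)-3,3-dimethyloxiran-2-yl]methyl}phenoxy](tert-butyl)dimethylsilane | CC1(C)O[C@@H]1Cc1cc(Br)cc(OCc2ccccc2)c1O[Si](C)(C)C(C)(C)C | intermediate
10 | 2-(benzyloxy)-4-bromo-6-{[(2R)-3,3-dimethyloxiran-2-yl]methyl}phenol | CC1(C)O[C@@H]1Cc1cc(Br)cc(OCc2ccccc2)c1O | intermediate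
11 | (3R)-8-(benzyloxy)-6-bromo-2,2-dimethylchroman-3-ol | CC1(C)Oc2c(OCc3ccccc3)cc(Br)cc2C[C@H]1O | intermediate
12 | {[(3R)-8-(benzyloxy)-6-bromo-2,2-dimethylchroman-3-yl]oxy}(tert-butyl)dimethylsilane | CC1(C)Oc2c(OCc3ccccc3)cc(Br)cc2C[C@H]1O[Si](C)(C)C(C)(C)C | intermediate
13 | (3R)-8-(benzyloxy)-6-bromo-3-[(tert-butyldimethylsilyl)oxy]-2,2-dimethylchroman-4-ylium (formed in situ) | CC1(C)Oc2c(OCc3ccccc3)cc(Br)cc2[CH+][C@H]1O[Si](C)(C)C(C)(C)C | intermediate
14 | (3R,4S)-8-(benzyloxy)-6-bromo-3-[(tert-butyldimethylsilyl)oxy]-2,2-dimethylchroman-4-ol | CC1(C)Oc2c(OCc3ccccc3)cc(Br)cc2[C@H](O)[C@H]1O[Si](C)(C)C(C)(C)C | intermediate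
15 | (3R,4S)-8-(benzyloxy)-6-bromo-3,4-bis[(tert-butyldimethylsilyl)oxy]-2,2-dimethylchromane | CC1(C)Oc2c(OCc3ccccc3)cc(Br)cc2[C@H](O[Si](C)(C)C(C)(C)C)[C@H]1O[Si](C)(C)C(C)(C)C | intermediate
16 | {(3R,4S)-8-(benzyloxy)-3,4-bis[(tert-butyldimethylsilyl)oxy]-2,2-dimethylchroman-6-yl}lithium (formed in situ) | CC1(C)Oc2c(OCc3ccccc3)cc([Li])cc2[C@H](O[Si](C)(C)C(C)(C)C)[C@H]1O[Si](C)(C)C(C)(C)C | intermediate
17 | lithium {(3R,4S)-8-(benzyloxy)-3,4-bis[(tert-butyldimethylsilyl)oxy]-2,2-dimethylchroman-6-yl}tris(propan-2-yloxy)borate (formed in situ) | CC1(C)Oc2c(OCc3ccccc3)cc([B-](OC(C)C)(OC(C)C)OC(C)C)cc2[C@H](O[Si](C)(C)C(C)(C)C)[C@H]1O[Si](C)(C)C(C)(C)C.[Li+] | intermediate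
18 | {(3R,4S)-8-(benzyloxy)-3,4-bis[(tert-butyldimethylsilyl)oxy]-2,2-dimethylchroman-6-yl}boronic acid | CC1(C)Oc2c(OCc3ccccc3)cc(B(O)O)cc2[C@H](O[Si](C)(C)C(C)(C)C)[C@H]1O[Si](C)(C)C(C)(C)C | intermediate
19 | 7-hydroxychromone (7-hydroxy-4H-chromen-4-one) | O=c1ccoc2cc(O)ccc12 | starting material
20 | 7-(benzyloxy)-4H-chromen-4-one | O=c1ccoc2cc(OCc3ccccc3)ccc12 | intermediate
21 | (2S)-7-(benzyloxy)-2-{(3R,4S)-8-(benzyloxy)-3,4-bis[(tert-butyldimethylsilyl)oxy]-2,2-dimethylchroman-6-yl}chroman-4-one | CC1(C)Oc2c(OCc3ccccc3)cc([C@@H]3CC(=O)c4ccc(OCc5ccccc5)cc4O3)cc2[C@H](O[Si](C)(C)C(C)(C)C)[C@H]1O[Si](C)(C)C(C)(C)C | intermediate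
22 | (2S)-2-{(3R,4S)-3,4-bis[(tert-butyldimethylsilyl)oxy]-8-hydroxy-2,2-dimethylchroman-6-yl}-7-hydroxychroman-4-one | CC1(C)Oc2c(O)cc([C@@H]3CC(=O)c4ccc(O)cc4O3)cc2[C@H](O[Si](C)(C)C(C)(C)C)[C@H]1O[Si](C)(C)C(C)(C)C | intermediate
23 | (2S)-7-hydroxy-2-[(3R,4S)-3,4,8-trihydroxy-2,2-dimethylchroman-6-yl]chroman-4-one | CC1(C)Oc2c(O)cc([C@@H]3CC(=O)c4ccc(O)cc4O3)cc2[C@H](O)[C@H]1O | target

Total step count: 16 steps.
Longest linear sequence: 15 steps (steps 1–12 and 14–16, from compound 1); the chromone branch contributes step 13.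

Steps most likely to fail

Step 10 (oxygenation of C4'). Three things may go wrong here. Hydride abstraction may be slow, because ring B offers the C4' cation only the O1' donor and no para alkoxy group. The new carbinol may be oxidised further to the ketone. The cation may also be captured by water with poor facial selectivity, or be lost through a 1,2-hydride shift from C3'. The fallback sets out from 12 and comes back at 15; it makes the over-oxidation the intended reaction and sets C4' by intramolecular hydride delivery. Compound 12 with excess DDQ in wet dioxane at 60 °C should give (3S)-8-(benzyloxy)-6-bromo-3-[(tert-butyldimethylsilyl)oxy]-2,2-dimethylchroman-4-one F1 (the descriptor changes through priorities only, not in space). HF·pyridine in THF should then free the α-hydroxy ketone (3S)-8-(benzyloxy)-6-bromo-3-hydroxy-2,2-dimethylchroman-4-one F2. Me4NBH(OAc)3 in MeCN/AcOH at −20 °C binds to the C3' oxygen and delivers hydride to the carbonyl face on the side of that oxygen, which should give the trans diol (3R,4S)-8-(benzyloxy)-6-bromo-2,2-dimethylchromane-3,4-diol F3. TBSOTf (2.5 equiv) with 2,6-lutidine converts F3 into 15. If C–H oxidation at C4' fails altogether, the chromene sequence given below for step 8 reaches 15 without it.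

Step 14 (conjugate addition). Protodeboronation of the electron-rich boronic acid may outrun carbopalladation, traces of fluoride from NH4PF6 may erode the silyl ethers at 60 °C, or the catalyst may discriminate the two faces of C2 insufficiently. The fallback sets out from 15 and comes back at 21; it builds the pyranone ring by oxa-Michael closure instead. Bromine–lithium exchange on 15 (n-BuLi, THF, −78 °C) and quenching with DMF should give (3R,4S)-8-(benzyloxy)-3,4-bis[(tert-butyldimethylsilyl)oxy]-2,2-dimethylchromane-6-carbaldehyde F4. Claisen–Schmidt condensation of F4 with commercial 1-[4-(benzyloxy)-2-hydroxyphenyl]ethanone (KOH, EtOH, rt) should give (E)-1-[4-(benzyloxy)-2-hydroxyphenyl]-3-{(3R,4S)-8-(benzyloxy)-3,4-bis[(tert-butyldimethylsilyl)oxy]-2,2-dimethylchroman-6-yl}prop-2-en-1-one F5. Intramolecular oxa-Michael addition (NaOAc, EtOH, reflux, optionally with a quinine-derived bifunctional thiourea to bias the new centre) should give 21 together with its C2 epimer (2R)-7-(benzyloxy)-2-{(3R,4S)-8-(benzyloxy)-3,4-bis[(tert-butyldimethylsilyl)oxy]-2,2-dimethylchroman-6-yl}chroman-4-one F6. Because the chroman unit is enantiopure the two are diastereomers and should be separable by preparative HPLC, and F6 can be returned to the equilibrium through F5.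

Step 8 (key ring closure). The closure may leak into the 5-exo mode at C3', the opened epoxide may undergo a hydride shift to a ketone, or phenol 10 may cyclise unselectively during handling before the strong acid is present. The fallback sets out from 4 and comes back at 15; it forms ring D without any epoxide opening by the phenol. Heating 4 in PhNEt2 at 190 °C (propargyl Claisen rearrangement, 1,5-hydrogen shift, 6π-electrocyclisation) should give 8-(benzyloxy)-6-bromo-2,2-dimethyl-2H-chromene F7. Jacobsen–Katsuki epoxidation with (R,R)-[N,N'-bis(3,5-di-tert-butylsalicylidene)cyclohexane-1,2-diaminato]manganese chloride (a trivalent manganese complex), NaOCl and 4-phenylpyridine N-oxide in CH2Cl2 at 0 °C should give (3R,4R)-8-(benzyloxy)-6-bromo-3,4-epoxy-2,2-dimethylchromane F8. Dilute HClO4 in acetone/H2O opens F8 at the benzylic C4' with inversion to the trans diol (3R,4S)-8-(benzyloxy)-6-bromo-2,2-dimethylchromane-3,4-diol F3, and bis-silylation (TBSOTf, 2,6-lutidine) gives 15.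

Further compounds

F1 | step 10 | (3S)-8-(benzyloxy)-6-bromo-3-[(tert-butyldimethylsilyl)oxy]-2,2-dimethylchroman-4-one | CC1(C)Oc2c(OCc3ccccc3)cc(Br)cc2C(=O)[C@H]1O[Si](C)(C)C(C)(C)C
F2 | step 10 | (3S)-8-(benzyloxy)-6-bromo-3-hydroxy-2,2-dimethylchroman-4-one | CC1(C)Oc2c(OCc3ccccc3)cc(Br)cc2C(=O)[C@H]1O
F3 | step 10 | (3R,4S)-8-(benzyloxy)-6-bromo-2,2-dimethylchromane-3,4-diol | CC1(C)Oc2c(OCc3ccccc3)cc(Br)cc2[C@H](O)[C@H]1O
F4 | step 14 | (3R,4S)-8-(benzyloxy)-3,4-bis[(tert-butyldimethylsilyl)oxy]-2,2-dimethylchromane-6-carbaldehyde | CC1(C)Oc2c(OCc3ccccc3)cc(C=O)cc2[C@H](O[Si](C)(C)C(C)(C)C)[C@H]1O[Si](C)(C)C(C)(C)C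
F5 | step 14 | (E)-1-[4-(benzyloxy)-2-hydroxyphenyl]-3-{(3R,4S)-8-(benzyloxy)-3,4-bis[(tert-butyldimethylsilyl)oxy]-2,2-dimethylchroman-6-yl}prop-2-en-1-one | CC1(C)Oc2c(OCc3ccccc3)cc(/C=C/C(=O)c3ccc(OCc4ccccc4)cc3O)cc2[C@H](O[Si](C)(C)C(C)(C)C)[C@H]1O[Si](C)(C)C(C)(C)C
F6 | step 14 | (2R)-7-(benzyloxy)-2-{(3R,4S)-8-(benzyloxy)-3,4-bis[(tert-butyldimethylsilyl)oxy]-2,2-dimethylchroman-6-yl}chroman-4-one | CC1(C)Oc2c(OCc3ccccc3)cc([C@H]3CC(=O)c4ccc(OCc5ccccc5)cc4O3)cc2[C@H](O[Si](C)(C)C(C)(C)C)[C@H]1O[Si](C)(C)C(C)(C)C
F7 | step 8 | 8-(benzyloxy)-6-bromo-2,2-dimethyl-2H-chromene | CC1(C)C=Cc2cc(Br)cc(OCc3ccccc3)c2O1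
F8 | step 8 | (3R,4R)-8-(benzyloxy)-6-bromo-3,4-epoxy-2,2-dimethylchromane | CC1(C)Oc2c(OCc3ccccc3)cc(Br)cc2[C@H]3O[C@@H]13
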